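**Retrosynthetic overview**
1. Target ⇐ AcOH opening (at allylic C2, inversion) of the 2β,3β-vinyl epoxide 25; the 11-membered ring is closed last, at C8–C9, by a Ni/Cr coupling of a C8 enol triflate with the C9 aldehyde.
2. C9–C14 and C20 are (S)-citronellal, joined at C1–C14 by a first Ni/Cr coupling of the ring B enol triflate.
3. Ring B oxidation pattern: C1 ketone → C2=C3 enone → convex epoxide → C1 enol triflate.
4. Ring A is welded onto ring B together with a sacrificial cyclobutane by an intramolecular enone–olefin [2+2] photocycloaddition; retro-ene opening of the cyclobutane leaves C7/C16 cis and a 2-propenyl group at C7.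
5. Ring B comes from an enantioselective Robinson annulation of melonal with ethyl vinyl ketone (sets quaternary C4). Ring order: B → A (with cyclobutane) → 11-membered ring.

Assumption: the sense of induction of the chiral reagents ((R)-ligand in step 8, (S)-ligand in step 12) is taken as written; where one induces the opposite sense, its enantiomer is used.

Numbering: trinervitane numbers of the target are used throughout (C1=C15 alkene, C17 methyl on C15; C2 OAc; C3 OH; C4 quaternary with C18 methyl; ring A = C4–C5–C6–C7–C16; C8=C19H2; C9 OAc; C12 with C20 methyl; C14 OAc); β is the face carrying the C18 methyl.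

**Step 1**
Reactants: 1 2,6-dimethylhept-5-enal (melonal, racemic); 2 pent-1-en-3-one (ethyl vinyl ketone)
Product: 4 (4R)-2,4-dimethyl-4-(4-methylpent-3-en-1-yl)cyclohex-2-en-1-one, via Michael adduct 3 (not isolated)
Conditions: N-(4-dodecylphenylsulfonyl)pyrrolidine-2-carboxamide (20 mol %; whichever enantiomer gives (4R)-4), 4 Å MS, ClCH2CH2Cl, rt; then KOH, MeOH, rt
Reagents that add atoms: none
Why: Organocatalytic asymmetric Robinson annulation, in which the enamine of the α-branched aldehyde (its own stereocentre is erased) adds to the vinyl ketone from the face directed by the sulfonamide N–H to create quaternary C4 (R), and the only possible six-ring aldol condensation (C15 onto the neopentyl aldehyde) closes ring B.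

**Step 2**
Reactants: 4 (4R)-2,4-dimethyl-4-(4-methylpent-3-en-1-yl)cyclohex-2-en-1-one
Product: 5 tricyclic cyclobutane ketone (photoadduct; new bonds C16–C7 and C15–C8; gem-dimethyl on C8; C17 methyl, C18 methyl, H7 and H16 all β)
Conditions: hν (350 nm), MeCN/acetone (9:1), 0.01 M, rt
Reagents that add atoms: none
Why: Intramolecular enone–olefin [2+2] photocycloaddition (rule of five), in which C16 bonds to C7 through a five-membered ring on the face of the C4 tether (necessarily cis-fused, so H16 is syn to the C18 methyl) and the 1,4-biradical then closes C15–C8, so that ring A and a cyclobutane form together and C7, C15 and C16 are fixed relative to C4.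

**Step 3**
Reactants: 5 tricyclic cyclobutane ketone
Product: 7 (3R,3aS,7aR)-4,7a-dimethyl-3-(prop-1-en-2-yl)octahydro-5H-inden-5-one, via enol 6 (not isolated)
Conditions: PhMe, 200–220 °C, sealed tube
Reagents that add atoms: none
Why: Proposed new method: a strain-driven thermal retro-ene fragmentation through the six-membered array O=C1–C15–C8–CH2–H cleaves the congested C15–C8 bond and gives the enol plus the 2-propenyl group, so C7 keeps the cis relation to C15 that the cyclobutane enforced (C15 becomes an inconsequential epimer mixture); the closest known reactions are the retro-ene (enolene) ring opening of cis-2-alkyl cyclopropyl and cyclobutyl ketones and the Norrish type 2 cleavage.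

**Step 4**
Reactants: 7 (3R,3aS,7aR)-4,7a-dimethyl-3-(prop-1-en-2-yl)octahydro-5H-inden-5-one
Product: 9 (3R,3aS,7aR)-4,7a-dimethyl-3-(prop-1-en-2-yl)-1,2,3,3a,4,7a-hexahydro-5H-inden-5-one, via silyl enol ether 8 (not isolated)
Conditions: LiN(iPr)2, Me3SiCl, THF, −78 °C; then Pd(OAc)2, MeCN, rt
Reagents that add atoms: none
Why: Ito–Saegusa oxidation, in which kinetic deprotonation at the unhindered C2 methylene (not the tertiary C15–H) gives the less substituted silyl enol ether that divalent palladium dehydrogenates to the C2=C3 enone; no stereocentre is formed.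

**Step 5**
Reactants: 9 C2=C3 enone
Product: 10 2β,3β-epoxy ketone (oxirane syn to the C18 methyl)
Conditions: H2O2 (30 % aq), NaOH, MeOH, 0 °C
Reagents that add atoms: hydrogen peroxide, OO
Why: Weitz–Scheffer nucleophilic epoxidation, in which hydroperoxide adds to C3 on the convex face of the cis-fused bicycle, anti to ring A and its α-oriented 2-propenyl group, which sets C2 and C3.

**Step 6**
Reactants: 10 2β,3β-epoxy ketone
Product: 12 2β,3β-epoxy-7α-(prop-1-en-2-yl) ring AB enol triflate (C1–OTf; C1=C15), via potassium enolate 11 (not isolated)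
Conditions: KN(SiMe3)2, THF, −78 °C; then PhNTf2, −78 to 0 °C
Reagents that add atoms: N-phenylbis(trifluoromethanesulfonimide), O=S(=O)(N(c1ccccc1)S(=O)(=O)C(F)(F)F)C(F)(F)F
Why: Enol triflate formation, in which the only enolisable α-hydrogen (C15–H) is removed and the tetrasubstituted enolate is O-sulfonylated, fixing the future C1=C15 double bond and removing the C15 stereocentre.

**Step 7**
Reactants: 12 ring AB enol triflate with 2-propenyl group
Product: 14 2β,3β-epoxy-7α-acetyl ring AB enol triflate (methyl ketone), via ozonide 13 (not isolated)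
Conditions: O3, CH2Cl2, −78 °C; then PPh3, −78 °C to rt
Reagents that add atoms: ozone, [O-][O+]=O
Why: Ozonolysis, in which the electron-rich 1,1-disubstituted alkene is cleaved much faster than the triflate-bearing tetrasubstituted alkene, and the neutral reductive work-up leaves the now enolisable C7 centre untouched.

**Step 8**
Reactants: 14 7α-acetyl ring AB enol triflate; 15 (3S)-3,7-dimethyloct-6-enal ((S)-citronellal)
Product: 17 (14S)-allylic alcohol (C1–C14 bond; citronellyl chain on C1), via alkenylchromium species 16 (not isolated)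
Conditions: CrCl2 (4 equiv), NiCl2 (5 mol %), (R)-N-[2-(4-isopropyl-4,5-dihydrooxazol-2-yl)-6-methylphenyl]methanesulfonamide (4 equiv), Et3N (4 equiv), THF, rt
Reagents that add atoms: none
Why: Asymmetric Nozaki–Hiyama–Kishi coupling, in which zerovalent nickel inserts into the vinyl triflate, transmetallation gives the alkenylchromium species that adds to the aldehyde and not to the methyl ketone, and the chromium-bound chiral sulfonamide selects the aldehyde face to set C14 (S), while C12 (S) comes unchanged from 15.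

**Step 9**
Reactants: 17 (14S)-allylic alcohol
Product: 18 (14S)-acetate
Conditions: Ac2O, pyridine, DMAP (cat.), CH2Cl2, 0 °C to rt
Reagents that add atoms: acetic anhydride, CC(=O)OC(C)=O
Why: DMAP-catalysed acylation of the secondary allylic alcohol installs the C14 acetate without touching any stereocentre.

**Step 10**
Reactants: 18 (14S)-acetate with C8 methyl ketone
Product: 20 C8 enol triflate (7α-[1-(triflyloxy)vinyl]; 14S acetate), via potassium enolate 19 (not isolated)
Conditions: KN(SiMe3)2 (1.05 equiv), THF, −78 °C; then PhNTf2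
Reagents that add atoms: N-phenylbis(trifluoromethanesulfonimide), O=S(=O)(N(c1ccccc1)S(=O)(=O)C(F)(F)F)C(F)(F)F
Why: Kinetic enolate formation at the methyl group of the methyl ketone (more acidic than the acetate, less hindered than C7–H) followed by O-triflation gives the 2-triflyloxy-1-alkene without epimerising C7.

**Step 11**
Reactants: 20 C8 enol triflate with trisubstituted chain alkene
Product: 22 C9 aldehyde (seco aldehyde enol triflate), via diol 21 (not isolated)
Conditions: OsO4 (2 mol %), NaIO4, 2,6-lutidine, 1,4-dioxane/H2O (3:1), rt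
Reagents that add atoms: osmium tetroxide, O=[Os](=O)(=O)=O; sodium periodate, [Na+].[O-][I](=O)(=O)=O
Why: Lemieux–Johnson oxidation, in which OsO4 dihydroxylates the unhindered electron-rich trisubstituted alkene in preference to the hindered tetrasubstituted alkene and the electron-poor enol triflate, and periodate cleaves the diol to the C9 aldehyde.

**Step 12**
Reactants: 22 C9 aldehyde with C8 enol triflate
Product: 24 (9R)-2β,3β-epoxytrinervita-1(15),8(19)-diene-9,14-diol 14-acetate, via alkenylchromium species 23 (not isolated)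
Conditions: CrCl2 (6 equiv), NiCl2 (10 mol %), (S)-N-[2-(4-isopropyl-4,5-dihydrooxazol-2-yl)-6-methylphenyl]methanesulfonamide (6 equiv), Et3N (6 equiv), THF, 0.002 M, slow addition, rt
Reagents that add atoms: none
Why: Intramolecular asymmetric Nozaki–Hiyama–Kishi reaction under high dilution closes the 11-membered ring at C8–C9 and gives the 2-methylene allylic alcohol directly, with the chiral chromium sulfonamide complex setting C9 (R).

**Step 13**
Reactants: 24 (9R)-macrocyclic alcohol
Product: 25 2β,3β-epoxytrinervita-1(15),8(19)-diene-9,14-diyl diacetate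
Conditions: Ac2O, pyridine, DMAP (cat.), CH2Cl2, 0 °C to rt
Reagents that add atoms: acetic anhydride, CC(=O)OC(C)=O
Why: Acylation of the remaining secondary allylic alcohol installs the C9 acetate without touching any stereocentre.

**Step 14**
Reactants: 25 2β,3β-epoxy diacetate
Product: 26 (2R,3R,4S,7R,9R,12S,14S,16S)-trinervita-1(15),8(19)-diene-2,3,9,14-tetrol 2,9,14-triacetate (CNP0318778.1)
Conditions: AcOH, NaOAc, 60 °C
Reagents that add atoms: acetic acid, CC(=O)O
Why: Regio- and stereospecific opening of the vinyl epoxide, in which acetate attacks the allylic, less hindered C2 (not the neopentyl C3) with inversion (SN2, trans-diaxial), gives the trans 2-acetoxy-3-hydroxy pattern with the free hydroxyl at C3.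

**Compound list**
1 | 2,6-dimethylhept-5-enal (melonal, racemic) | CC(C)=CCCC(C)C=O | starting material
2 | pent-1-en-3-one (ethyl vinyl ketone) | C=CC(=O)CC | starting material
3 | (2R)-2-methyl-2-(4-methylpent-3-en-1-yl)-5-oxoheptanal (Michael adduct) | O=C[C@](C)(CCC=C(C)C)CCC(=O)CC | intermediate (not isolated)
4 | (4R)-2,4-dimethyl-4-(4-methylpent-3-en-1-yl)cyclohex-2-en-1-one | O=C1C(C)=C[C@](C)(CCC=C(C)C)CC1 | intermediate
5 | tricyclic cyclobutane ketone: ring B cyclohexanone (C1=O), ring A (C4–C5–C6–C7–C16), cyclobutane C15–C16–C7–C8 with gem-dimethyl C8; C17 methyl, C18 methyl, H7, H16 β | O=C2[C@@]4(C)[C@@H]3[C@H](C4(C)C)CC[C@]3(C)CC2 | intermediate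
6 | enol of 7 (C1(OH)=C15), 7α-(prop-1-en-2-yl) | OC2=C(C)[C@@H]3[C@H](C(C)=C)CC[C@]3(C)CC2 | intermediate (not isolated)
7 | (3R,3aS,7aR)-4,7a-dimethyl-3-(prop-1-en-2-yl)octahydro-5H-inden-5-one (cis-fused; H7, H16, C18 methyl β; 2-propenyl α; C15 epimers) | O=C2C(C)[C@@H]3[C@H](C(C)=C)CC[C@]3(C)CC2 | intermediate
8 | kinetic trimethylsilyl enol ether of 7 (C1=C2) | C[Si](C)(C)OC=2C(C)[C@@H]3[C@H](C(C)=C)CC[C@]3(C)CC=2 | intermediate (not isolated)
9 | (3R,3aS,7aR)-4,7a-dimethyl-3-(prop-1-en-2-yl)-1,2,3,3a,4,7a-hexahydro-5H-inden-5-one (C2=C3 enone; C15 epimers) | O=C2C(C)[C@@H]3[C@H](C(C)=C)CC[C@]3(C)C=C2 | intermediate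
10 | 2β,3β-epoxy ketone of 9 (oxirane syn to C18 methyl; C15 epimers) | O=C2C(C)[C@@H]3[C@H](C(C)=C)CC[C@]3(C)[C@H]4O[C@H]42 | intermediate
11 | potassium enolate of 10 (C1=C15) | [K+].[O-]C2=C(C)[C@@H]3[C@H](C(C)=C)CC[C@]3(C)[C@H]4O[C@H]42 | intermediate (not isolated)
12 | C1 enol triflate: 2β,3β-epoxy, C1=C15, 7α-(prop-1-en-2-yl) | O=S(=O)(OC2=C(C)[C@@H]3[C@H](C(C)=C)CC[C@]3(C)[C@H]4O[C@H]42)C(F)(F)F | intermediate
13 | 1,2,4-trioxolane (ozonide) of the 2-propenyl group of 12 (C8 epimers) | O=S(=O)(OC2=C(C)[C@@H]3[C@H](C5(C)OCOO5)CC[C@]3(C)[C@H]4O[C@H]42)C(F)(F)F | intermediate (not isolated)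
14 | C1 enol triflate with 7α-acetyl group (C8 methyl ketone), 2β,3β-epoxy | O=S(=O)(OC2=C(C)[C@@H]3[C@H](C(C)=O)CC[C@]3(C)[C@H]4O[C@H]42)C(F)(F)F | intermediate
15 | (3S)-3,7-dimethyloct-6-enal ((S)-citronellal) | O=CC[C@@H](C)CCC=C(C)C | starting material
16 | alkenylchromium dichloride from 14 (Cr on C1; ligand omitted) | Cl[Cr](Cl)C2=C(C)[C@@H]3[C@H](C(C)=O)CC[C@]3(C)[C@H]4O[C@H]42 | intermediate (not isolated)
17 | (14S)-allylic alcohol: (12S)-citronellyl chain on C1, 7α-acetyl, 2β,3β-epoxy, C1=C15 | CC(C)=CCC[C@H](C)C[C@H](O)C2=C(C)[C@@H]3[C@H](C(C)=O)CC[C@]3(C)[C@H]4O[C@H]42 | intermediate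
18 | (14S)-acetate of 17 | CC(C)=CCC[C@H](C)C[C@H](OC(C)=O)C2=C(C)[C@@H]3[C@H](C(C)=O)CC[C@]3(C)[C@H]4O[C@H]42 | intermediate
19 | potassium enolate of the C8 methyl ketone of 18 (C8=C19) | CC(C)=CCC[C@H](C)C[C@H](OC(C)=O)C2=C(C)[C@@H]3[C@H](C(=C)[O-])CC[C@]3(C)[C@H]4O[C@H]42.[K+] | intermediate (not isolated)
20 | C8 enol triflate: 7α-[1-(trifluoromethanesulfonyloxy)vinyl], (14S)-acetate, chain alkene intact | CC(C)=CCC[C@H](C)C[C@H](OC(C)=O)C2=C(C)[C@@H]3[C@H](C(=C)OS(=O)(=O)C(F)(F)F)CC[C@]3(C)[C@H]4O[C@H]42 | intermediate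
21 | diol from the trisubstituted chain alkene of 20 (secondary carbinol epimers) | CC(C)(O)C(O)CC[C@H](C)C[C@H](OC(C)=O)C2=C(C)[C@@H]3[C@H](C(=C)OS(=O)(=O)C(F)(F)F)CC[C@]3(C)[C@H]4O[C@H]42 | intermediate (not isolated)
22 | C9 aldehyde with C8 enol triflate, (12S), (14S)-acetate | O=CCC[C@H](C)C[C@H](OC(C)=O)C2=C(C)[C@@H]3[C@H](C(=C)OS(=O)(=O)C(F)(F)F)CC[C@]3(C)[C@H]4O[C@H]42 | intermediate
23 | alkenylchromium dichloride from 22 (Cr on C8; ligand omitted) | O=CCC[C@H](C)C[C@H](OC(C)=O)C2=C(C)[C@@H]3[C@H](C(=C)[Cr](Cl)Cl)CC[C@]3(C)[C@H]4O[C@H]42 | intermediate (not isolated)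
24 | (9R,12S,14S)-2β,3β-epoxytrinervita-1(15),8(19)-diene-9,14-diol 14-acetate | C=C1[C@H](O)CC[C@H](C)C[C@H](OC(C)=O)C2=C(C)[C@@H]3[C@H]1CC[C@]3(C)[C@H]4O[C@H]42 | intermediate
25 | (9R,12S,14S)-2β,3β-epoxytrinervita-1(15),8(19)-diene-9,14-diyl diacetate | C=C1[C@H](OC(C)=O)CC[C@H](C)C[C@H](OC(C)=O)C2=C(C)[C@@H]3[C@H]1CC[C@]3(C)[C@H]4O[C@H]42 | intermediate
26 | (2R,3R,4S,7R,9R,12S,14S,16S)-trinervita-1(15),8(19)-diene-2,3,9,14-tetrol 2,9,14-triacetate | C=C1[C@H](OC(C)=O)CC[C@H](C)C[C@H](OC(C)=O)C2=C(C)[C@@H]3[C@H]1CC[C@]3(C)[C@@H](O)[C@@H]2OC(C)=O | target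

**Step count**
Total: 14 steps. Longest linear sequence: 14 steps (from 1; 2 and 15 are used as bought).

**Three steps most likely to fail**

Step 1. The enantioselectivity for a methyl/primary-alkyl aldehyde may be modest. The fallback sets out from 1 and comes back at 4. Melonal is condensed with but-3-yn-2-one (pyrrolidine cat., then KOH) to the achiral 4-methyl-4-(4-methylpent-3-en-1-yl)cyclohexa-2,5-dien-1-one F1. This is desymmetrised by copper hydride conjugate reduction (Cu(OAc)2, DTBM-SEGPHOS of the chiral sense that gives the R enone, (EtO)2MeSiH, PhMe) to (4R)-4-methyl-4-(4-methylpent-3-en-1-yl)cyclohex-2-en-1-one F2. α-Iodination (I2, pyridine, CH2Cl2) gives (4R)-2-iodo-4-methyl-4-(4-methylpent-3-en-1-yl)cyclohex-2-en-1-one F3, and Suzuki methylation (MeB(OH)2, Pd(OAc)2, SPhos, K3PO4) returns to 4.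

Step 3. The retro-ene opening is unprecedented on this skeleton, and over-heating could let the product close again by a Conia-ene reaction of C15 onto the 2-propenyl group.

Step 12. Closure of the medium ring with ligand control of C9 may give the wrong or a mixed configuration. The fallback sets out from 22 and comes back at 24. The ring is closed with ligand-free CrCl2/NiCl2 (DMSO, high dilution) to 24 as a C9 epimer mixture. Dess–Martin periodinane then gives the macrocyclic enone 2β,3β-epoxy-9-oxotrinervita-1(15),8(19)-dien-14-yl acetate F4, which is reduced with (S)-2-methyl-CBS-oxazaborolidine and catecholborane (PhMe, −78 °C) to (9R)-24.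

**Further compounds**
F1 | step 1 | 4-methyl-4-(4-methylpent-3-en-1-yl)cyclohexa-2,5-dien-1-one | O=C1C=CC(C)(CCC=C(C)C)C=C1
F2 | step 1 | (4R)-4-methyl-4-(4-methylpent-3-en-1-yl)cyclohex-2-en-1-one | O=C1C=C[C@](C)(CCC=C(C)C)CC1
F3 | step 1 | (4R)-2-iodo-4-methyl-4-(4-methylpent-3-en-1-yl)cyclohex-2-en-1-one | O=C1C(I)=C[C@](C)(CCC=C(C)C)CC1
F4 | step 12 | (12S,14S)-2β,3β-epoxy-9-oxotrinervita-1(15),8(19)-dien-14-yl acetate | C=C1C(=O)CC[C@H](C)C[C@H](OC(C)=O)C2=C(C)[C@@H]3[C@H]1CC[C@]3(C)[C@H]4O[C@H]42
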